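**Assumption (one line):** (+)-Larixol is taken as the commercial normal-series labdane with the C5, C9, C10 configuration and the 6α-hydroxyl of the target. Labdane numbering is used for C1–C12 and C17–C20 (C17 on C8, C18 = 4α-CH2, C19 = 4β-CH3, C20 on C10); in the side chain C13 is the sp2 carbon with the exocyclic methylene, C14 and C15 are the carbinol carbons, and the butenolide is numbered C2′ (C=O), C3′ (CH), C4′ (C–CH3), C5′ (lactone CH on C15).

## Retrosynthetic overview

- Cut C12–C13 (sp3–sp2): a nickel-catalysed reductive coupling of a primary C12 iodide (rings A and B, C1–C12, C17–C20) with a C13 2-bromo-1-alkene that already carries the C14/C15 diol (as a dioxolane) and the butenolide.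
- Enabling feature: C13 is the fully substituted carbon of the exocyclic C13=CH2 group, and C12 is an unbranched CH2 two atoms from C9 of ring B. Neither atom is stereogenic, so the cut gives a 2-bromoalkene and an unhindered primary iodide and separates the decalin stereocentres from the side-chain stereocentres.
- Decalin half: rings A and B come intact from (+)-larixol (C5, C6, C9, C10). The side chain is cut back to C12 (KMnO4, then Baeyer–Villiger), C8 is set by α-epoxidation and hydride opening, and C18 is oxidised from the 6α-oxygen through a temporary oxolane ring, then a γ-lactone, which is reduced open.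
- Side-chain half: the dioxolane ring (C14, C15) comes from L-threitol acetonide; C13 is added by Ohira–Bestmann homologation and α-hydroalumination/bromination; the butenolide ring is closed last (asymmetric propiolate addition sets C5′, cuprate addition and lactonisation).
- Order of ring events: rings A and B (chiral pool), temporary oxolane and lactone on ring B (opened again), butenolide, coupling, then removal of silyl groups and the dioxolane.

Key step: step 16

## Route

Step 1
Reactants: 1 (+)-larixol
Product: 2 6α-hydroxy-14,15-dinorlabd-8(17)-en-13-one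
Conditions: KMnO4, acetone/H2O, 0 → 20 °C
Reagents that add atoms: none
Why: Permanganate degradation of the monosubstituted vinyl carbinol (alkene cleavage, then oxidative loss of the α-hydroxy acid carbon) should give the C13 methyl ketone, while the hindered exocyclic C8(17) alkene and the equatorial 6α-hydroxyl react more slowly; no ring stereocentre is touched.

Step 2
Reactants: 2 6α-hydroxy-14,15-dinorlabd-8(17)-en-13-one
Product: 4 8α,17-epoxy-6α-hydroxy-13,14,15,16-tetranorlabdan-12-yl acetate, via epoxy ketone 3 (not isolated)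
Conditions: (CF3CO)2O, urea·H2O2, Na2HPO4, CH2Cl2, 0 → 20 °C; then NaHCO3, MeOH/H2O
Reagents that add atoms: trifluoroperacetic acid, OOC(=O)C(F)(F)F
Why: Prilezhaev epoxidation of the exocyclic alkene should occur from the α face (equatorial attack, the β face being blocked by the axial C10 methyl), which sets C8 with O α and CH2 β; the same buffered peracid then effects a Baeyer–Villiger oxidation in which the primary C12 migrates in preference to methyl, and the bicarbonate wash removes any trifluoroacetate on O-6.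

Step 3
Reactants: 4 8α,17-epoxy-6α-hydroxy-13,14,15,16-tetranorlabdan-12-yl acetate
Product: 6 6α,18:8α,17-diepoxy-13,14,15,16-tetranorlabdan-12-yl acetate, via 18-iodo alcohol 5 (not isolated)
Conditions: PhI(OAc)2, I2, cyclohexane/CH2Cl2, hν (tungsten lamp), 40 °C
Reagents that add atoms: none
Why: Hypoiodite reaction (alkoxy radical, 1,5-hydrogen atom transfer, iodine transfer, ring closure): the equatorial 6α-oxygen and the equatorial 4α-methyl are both anti to C10 and lie about 2.5 Å apart, so the O-radical should abstract hydrogen from C18 only, and closure of the iodide to the oxolane fixes C4 with CH2O α and CH3 β.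

Step 4
Reactants: 6 6α,18:8α,17-diepoxy-13,14,15,16-tetranorlabdan-12-yl acetate
Product: 7 12-acetoxy-8α,17-epoxy-13,14,15,16-tetranorlabdan-18,6α-olide
Conditions: RuCl3·xH2O (cat.), NaIO4, EtOAc/MeCN/H2O, 20 °C
Reagents that add atoms: sodium periodate (oxygen delivered through catalytic RuO4), [Na+].[O-]I(=O)(=O)=O
Why: RuO4 oxidation of a cyclic ether to the γ-lactone should take place at the α-methylene C18, because the other α-hydrogen (6β-H) is axial and shielded by the C19 and C20 methyls; acetate and epoxide are inert.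

Step 5
Reactants: 7 12-acetoxy-8α,17-epoxy-13,14,15,16-tetranorlabdan-18,6α-olide
Product: 8 13,14,15,16-tetranorlabdane-6α,8α,12,18-tetraol
Conditions: LiAlH4, THF, 0 °C → reflux
Reagents that add atoms: none
Why: Hydride reduction should open the lactone to the 6α,18-diol, open the spiro-epoxide by attack at the C17 methylene (8α-OH and 8β-CH3, C8 untouched) and cleave the acetate, so one operation gives all four hydroxyls of the decalin half.

Step 6
Reactants: 8 13,14,15,16-tetranorlabdane-6α,8α,12,18-tetraol
Product: 10 6α,8α,18-tris(triethylsilyloxy)-13,14,15,16-tetranorlabdan-12-ol, via tetrakis(triethylsilyl) ether 9 (not isolated)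
Conditions: Et3SiOTf, 2,6-lutidine, CH2Cl2, −78 → 0 °C; then MeOH, PPTS (cat.), 0 °C
Reagents that add atoms: triethylsilyl trifluoromethanesulfonate, CC[Si](CC)(CC)OS(=O)(=O)C(F)(F)F
Why: The silyl triflate should silylate all four hydroxyls including the tertiary one, and mild acid methanolysis should then remove only the unhindered primary C12 silyl ether (the others are neopentyl, hindered secondary or tertiary); O-8 must stay capped because a free 8-hydroxyl would close onto an activated C12 to give an oxolane.

Step 7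
Reactants: 10 6α,8α,18-tris(triethylsilyloxy)-13,14,15,16-tetranorlabdan-12-ol
Product: 11 12-iodo-6α,8α,18-tris(triethylsilyloxy)-13,14,15,16-tetranorlabdane
Conditions: I2, PPh3, imidazole, CH2Cl2, 0 → 20 °C
Reagents that add atoms: iodine, II
Why: Appel-type iodination by SN2 displacement of the oxyphosphonium at the unhindered primary C12; silyl ethers are stable and no stereocentre is involved.

Step 8
Reactants: 12 (4S,5S)-2,2-dimethyl-1,3-dioxolane-4,5-dimethanol
Product: 13 [(4S,5S)-5-({[tert-butyl(dimethyl)silyl]oxy}methyl)-2,2-dimethyl-1,3-dioxolan-4-yl]methanol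
Conditions: NaH (1.0 equiv), THF, 0 °C; TBSCl (1.0 equiv)
Reagents that add atoms: tert-butyldimethylsilyl chloride, CC(C)(C)[Si](C)(C)Cl
Why: Mono-silylation of a C2-symmetric diol through its monoalkoxide; both hydroxyls are equivalent, so one product results, and the two dioxolane carbons (the future C14 and C15) already have the target configuration.

Step 9
Reactants: 13 [(4S,5S)-5-({[tert-butyl(dimethyl)silyl]oxy}methyl)-2,2-dimethyl-1,3-dioxolan-4-yl]methanol
Product: 14 (4R,5S)-5-({[tert-butyl(dimethyl)silyl]oxy}methyl)-2,2-dimethyl-1,3-dioxolane-4-carbaldehyde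
Conditions: Dess–Martin periodinane, CH2Cl2, 0 → 20 °C
Reagents that add atoms: none
Why: Dess–Martin oxidation of the primary alcohol; the α-stereocentre is held by the trans-dioxolane, which is also the thermodynamic isomer.

Step 10
Reactants: 14 (4R,5S)-5-({[tert-butyl(dimethyl)silyl]oxy}methyl)-2,2-dimethyl-1,3-dioxolane-4-carbaldehyde
Product: 15 tert-butyl{[(4S,5S)-5-ethynyl-2,2-dimethyl-1,3-dioxolan-4-yl]methoxy}dimethylsilane
Conditions: dimethyl (1-diazo-2-oxopropyl)phosphonate, K2CO3, MeOH, 0 → 20 °C
Reagents that add atoms: dimethyl (1-diazo-2-oxopropyl)phosphonate, COP(=O)(OC)C(=[N+]=[N-])C(C)=O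
Why: Ohira–Bestmann homologation turns the aldehyde carbon into the internal alkyne carbon (the future C13) and adds the terminal carbon; the mild base cannot erode C14 because the trans-dioxolane is the stable isomer.

Step 11
Reactants: 15 tert-butyl{[(4S,5S)-5-ethynyl-2,2-dimethyl-1,3-dioxolan-4-yl]methoxy}dimethylsilane
Product: 17 tert-butyl{[(4S,5R)-5-(1-bromoethenyl)-2,2-dimethyl-1,3-dioxolan-4-yl]methoxy}dimethylsilane, via alkenylalane 16 (not isolated)
Conditions: Ni(dppp)Cl2 (3 mol %), iBu2AlH, THF, 0 → 22 °C; then NBS, 0 °C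
Reagents that add atoms: N-bromosuccinimide, BrN1C(=O)CCC1=O
Why: Nickel-catalysed α-selective (Markovnikov) hydroalumination of a terminal alkyne, in which the bisphosphine ligand places aluminium on the internal carbon, followed by bromodealumination, should give the 2-bromo-1-alkene; the descriptor at the dioxolane carbon changes only because of substituent priority.

Step 12
Reactants: 17 tert-butyl{[(4S,5R)-5-(1-bromoethenyl)-2,2-dimethyl-1,3-dioxolan-4-yl]methoxy}dimethylsilane
Product: 18 [(4S,5R)-5-(1-bromoethenyl)-2,2-dimethyl-1,3-dioxolan-4-yl]methanol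
Conditions: Bu4NF, AcOH, THF, 0 → 20 °C
Reagents that add atoms: none
Why: Fluoride desilylation, buffered with acetic acid so that the alkenyl bromide is not dehydrobrominated.

Step 13
Reactants: 18 [(4S,5R)-5-(1-bromoethenyl)-2,2-dimethyl-1,3-dioxolan-4-yl]methanol
Product: 19 (4R,5R)-5-(1-bromoethenyl)-2,2-dimethyl-1,3-dioxolane-4-carbaldehyde
Conditions: Dess–Martin periodinane, CH2Cl2, 0 → 20 °C
Reagents that add atoms: none
Why: Dess–Martin oxidation under near-neutral conditions; the trans-dioxolane again protects the α-centre (C15) from epimerisation.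

Step 14
Reactants: 19 (4R,5R)-5-(1-bromoethenyl)-2,2-dimethyl-1,3-dioxolane-4-carbaldehyde
Product: 20 methyl (4R)-4-[(4S,5R)-5-(1-bromoethenyl)-2,2-dimethyl-1,3-dioxolan-4-yl]-4-hydroxybut-2-ynoate
Conditions: methyl propiolate, Me2Zn, (R,R)-ProPhenol (20 mol %), Ph3PO (40 mol %), toluene, 4 °C
Reagents that add atoms: methyl propiolate, C#CC(=O)OC
Why: Zinc–ProPhenol-catalysed asymmetric alkynylation: the dinuclear zinc catalyst of the (R,R) ligand is expected to deliver the alkynylzinc to the Re face of the aldehyde, which sets C5′ as R (syn to the C15 oxygen) under catalyst control against the Felkin–Anh preference of the α-alkoxy aldehyde.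

Step 15
Reactants: 20 methyl (4R)-4-[(4S,5R)-5-(1-bromoethenyl)-2,2-dimethyl-1,3-dioxolan-4-yl]-4-hydroxybut-2-ynoate
Product: 22 (5R)-5-[(4S,5R)-5-(1-bromoethenyl)-2,2-dimethyl-1,3-dioxolan-4-yl]-4-methylfuran-2(5H)-one, via Z-hydroxy enoate 21 (not isolated)
Conditions: Me2CuLi (from CuI and MeLi), THF, −78 °C; aq. NH4Cl, then 20 °C
Reagents that add atoms: lithium dimethylcuprate, [Li+].C[Cu-]C
Why: Syn conjugate addition of the cuprate to the ynoate puts the methyl on C4′ and leaves the ester cis to the C5′ carbinol, so the Z-hydroxy enoate should lactonise to the butenolide; C5′ is not touched and the alkenyl bromide is inert at −78 °C.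

Step 16
Reactants: 11 12-iodo-6α,8α,18-tris(triethylsilyloxy)-13,14,15,16-tetranorlabdane; 22 (5R)-5-[(4S,5R)-5-(1-bromoethenyl)-2,2-dimethyl-1,3-dioxolan-4-yl]-4-methylfuran-2(5H)-one
Product: 23 6α,8α,18-tris(triethylsilyl) ether 14,15-acetonide of the target
Conditions: NiBr2(dme) (10 mol %), 4,4′-di-tert-butyl-2,2′-bipyridine (10 mol %), Mn powder, NaI (0.5 equiv), DMA, 25 °C
Reagents that add atoms: none
Why: Nickel-catalysed reductive cross-electrophile coupling: bipyridine-ligated zerovalent nickel inserts into the C13–Br bond of 22, the divalent alkenylnickel bromide traps the primary C12 radical that low-valent nickel generates from the C–I bond of 11, and the trivalent alkyl(alkenyl)nickel forms the C12–C13 bond by reductive elimination, Mn powder returning the catalyst to the zerovalent state. The closest known reaction types are the nickel-catalysed reductive coupling of alkenyl bromides with primary alkyl iodides and the alkyl–alkenyl Negishi coupling. No ring is closed; rings A and B, the dioxolane and the butenolide are carried through intact. No stereocentre is formed, since C12 and C13 are not stereogenic and the nine existing stereocentres are not at the reacting atoms. The step needs cross- over homo-coupling, which is secured by the different activation of the two halides (two-electron oxidative addition at sp2 C–Br, one-electron activation at the unhindered primary sp3 C–I), and chemoselectivity, which is secured by the β,β-disubstituted butenolide being a poor radical acceptor, by the dioxolane oxygen on C14 being a poor leaving group, and by the silyl cap on O-8, which otherwise would close onto C12. In one operation the C16 decalin half and the C9 butenolide half give the complete C25 skeleton with the exocyclic methylene on C13 in its final place.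

Step 17
Reactants: 23 6α,8α,18-tris(triethylsilyl) ether 14,15-acetonide of the target
Product: 24 CNP0301623.1 (target)
Conditions: 2 M aq. HCl, THF/MeOH, 0 → 20 °C
Reagents that add atoms: none
Why: Acid hydrolysis should remove the three silyl ethers and the isopropylidene acetal; dilute acid at room temperature should neither protonate the 1,1-disubstituted alkene (deactivated by the allylic C14 oxygen) nor ionise the tertiary C8 hydroxyl, and no stereocentre is affected.

## Compound list

1 | (+)-larixol, (13S)-labda-8(17),14-diene-6α,13-diol | C=C[C@@](C)(O)CC[C@@H]1[C@@]2(C)CCCC(C)(C)[C@@H]2[C@@H](O)CC1=C | starting material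
2 | 6α-hydroxy-14,15-dinorlabd-8(17)-en-13-one | CC(=O)CC[C@@H]1[C@@]2(C)CCCC(C)(C)[C@@H]2[C@@H](O)CC1=C | intermediate
3 | 8α,17-epoxy-6α-hydroxy-14,15-dinorlabdan-13-one (not isolated) | CC(=O)CC[C@@H]1[C@@]2(C)CCCC(C)(C)[C@@H]2[C@@H](O)C[C@@]1(C3)O3 | intermediate
4 | 8α,17-epoxy-6α-hydroxy-13,14,15,16-tetranorlabdan-12-yl acetate | CC(=O)OCC[C@@H]1[C@@]2(C)CCCC(C)(C)[C@@H]2[C@@H](O)C[C@@]1(C3)O3 | intermediate
5 | 8α,17-epoxy-6α-hydroxy-18-iodo-13,14,15,16-tetranorlabdan-12-yl acetate (not isolated) | CC(=O)OCC[C@@H]1[C@@]2(C)CCC[C@@](C)(CI)[C@@H]2[C@@H](O)C[C@@]1(C3)O3 | intermediate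
6 | 6α,18:8α,17-diepoxy-13,14,15,16-tetranorlabdan-12-yl acetate | CC(=O)OCC[C@@H]1[C@@]2(C)CCC[C@@](C)(CO5)[C@@H]2[C@@H]5C[C@@]1(C3)O3 | intermediate
7 | 12-acetoxy-8α,17-epoxy-13,14,15,16-tetranorlabdan-18,6α-olide | CC(=O)OCC[C@@H]1[C@@]2(C)CCC[C@@](C)(C(=O)O5)[C@@H]2[C@@H]5C[C@@]1(C3)O3 | intermediate
8 | 13,14,15,16-tetranorlabdane-6α,8α,12,18-tetraol | OCC[C@@H]1[C@@]2(C)CCC[C@@](C)(CO)[C@@H]2[C@@H](O)C[C@@]1(C)O | intermediate
9 | 6α,8α,12,18-tetrakis(triethylsilyloxy)-13,14,15,16-tetranorlabdane (not isolated) | CC[Si](CC)(CC)OCC[C@@H]1[C@@]2(C)CCC[C@@](C)(CO[Si](CC)(CC)CC)[C@@H]2[C@@H](O[Si](CC)(CC)CC)C[C@@]1(C)O[Si](CC)(CC)CC | intermediate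
10 | 6α,8α,18-tris(triethylsilyloxy)-13,14,15,16-tetranorlabdan-12-ol | OCC[C@@H]1[C@@]2(C)CCC[C@@](C)(CO[Si](CC)(CC)CC)[C@@H]2[C@@H](O[Si](CC)(CC)CC)C[C@@]1(C)O[Si](CC)(CC)CC | intermediate
11 | 12-iodo-6α,8α,18-tris(triethylsilyloxy)-13,14,15,16-tetranorlabdane | ICC[C@@H]1[C@@]2(C)CCC[C@@](C)(CO[Si](CC)(CC)CC)[C@@H]2[C@@H](O[Si](CC)(CC)CC)C[C@@]1(C)O[Si](CC)(CC)CC | intermediate
12 | (4S,5S)-2,2-dimethyl-1,3-dioxolane-4,5-dimethanol (2,3-O-isopropylidene-L-threitol) | OC[C@@H]1OC(C)(C)O[C@H]1CO | starting material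
13 | [(4S,5S)-5-({[tert-butyl(dimethyl)silyl]oxy}methyl)-2,2-dimethyl-1,3-dioxolan-4-yl]methanol | OC[C@@H]1OC(C)(C)O[C@H]1CO[Si](C)(C)C(C)(C)C | intermediate
14 | (4R,5S)-5-({[tert-butyl(dimethyl)silyl]oxy}methyl)-2,2-dimethyl-1,3-dioxolane-4-carbaldehyde | O=C[C@@H]1OC(C)(C)O[C@H]1CO[Si](C)(C)C(C)(C)C | intermediate
15 | tert-butyl{[(4S,5S)-5-ethynyl-2,2-dimethyl-1,3-dioxolan-4-yl]methoxy}dimethylsilane | C#C[C@@H]1OC(C)(C)O[C@H]1CO[Si](C)(C)C(C)(C)C | intermediate
16 | diisobutyl[1-(dioxolanyl)ethenyl]alane, aluminium on the internal alkene carbon, dioxolane as in 15 (not isolated) | C=C([Al](CC(C)C)CC(C)C)[C@@H]1OC(C)(C)O[C@H]1CO[Si](C)(C)C(C)(C)C | intermediate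
17 | tert-butyl{[(4S,5R)-5-(1-bromoethenyl)-2,2-dimethyl-1,3-dioxolan-4-yl]methoxy}dimethylsilane | C=C(Br)[C@@H]1OC(C)(C)O[C@H]1CO[Si](C)(C)C(C)(C)C | intermediate
18 | [(4S,5R)-5-(1-bromoethenyl)-2,2-dimethyl-1,3-dioxolan-4-yl]methanol | C=C(Br)[C@@H]1OC(C)(C)O[C@H]1CO | intermediate
19 | (4R,5R)-5-(1-bromoethenyl)-2,2-dimethyl-1,3-dioxolane-4-carbaldehyde | C=C(Br)[C@@H]1OC(C)(C)O[C@H]1C=O | intermediate
20 | methyl (4R)-4-[(4S,5R)-5-(1-bromoethenyl)-2,2-dimethyl-1,3-dioxolan-4-yl]-4-hydroxybut-2-ynoate | C=C(Br)[C@@H]1OC(C)(C)O[C@H]1[C@H](O)C#CC(=O)OC | intermediate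
21 | methyl (2Z,4R)-4-[(4S,5R)-5-(1-bromoethenyl)-2,2-dimethyl-1,3-dioxolan-4-yl]-4-hydroxy-3-methylbut-2-enoate (not isolated) | C=C(Br)[C@@H]1OC(C)(C)O[C@H]1[C@H](O)/C(C)=C\C(=O)OC | intermediate
22 | (5R)-5-[(4S,5R)-5-(1-bromoethenyl)-2,2-dimethyl-1,3-dioxolan-4-yl]-4-methylfuran-2(5H)-one | C=C(Br)[C@@H]1OC(C)(C)O[C@H]1[C@@H]2OC(=O)C=C2C | intermediate
23 | 6α,8α,18-tris(triethylsilyl) ether 14,15-acetonide of the target | C=C(CC[C@@H]1[C@@]2(C)CCC[C@@](C)(CO[Si](CC)(CC)CC)[C@@H]2[C@@H](O[Si](CC)(CC)CC)C[C@@]1(C)O[Si](CC)(CC)CC)[C@@H]3OC(C)(C)O[C@H]3[C@@H]4OC(=O)C=C4C | intermediate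
24 | CNP0301623.1 | C=C(CC[C@@H]1[C@@]2(C)CCC[C@@](C)(CO)[C@@H]2[C@@H](O)C[C@@]1(C)O)[C@H](O)[C@@H](O)[C@@H]1OC(=O)C=C1C | target

## Step count and risks

Total step count: 17. Longest linear sequence: 10 steps (12 → 24, steps 8–15, 16, 17); the decalin branch is 9 steps (1 → 24).

The three steps most likely to fail:

**Step 3 (remote oxidation of C18).** Fragmentation of the 6-alkoxy radical (β-scission of C5–C6) or iodine-induced opening of the spiro-epoxide may outrun the 1,5-hydrogen transfer. The fallback replaces the radical relay by a metal-catalysed, hydroxyl-directed C–H silylation; it sets out from 4 and returns at 8, bypassing 6 and 7. Compound 4 is silylated with Et2SiH2 and [Ir(cod)OMe]2 (cat.) to the diethylhydrosilyl ether F1. Heating with [Rh(cod)Cl]2/Xantphos and norbornene in THF should close the six-membered oxasilinane F2 by silylation of the δ C–H bond at C18; the γ carbons C4, C8 and C10 carry no hydrogen and C18 is the nearest methyl. Tamao–Fleming oxidation (H2O2, KHCO3, KF, THF/MeOH) gives the 6α,18-diol F3, and LiAlH4 then opens the epoxide and cleaves the acetate to give 8.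

**Step 14 (C5′ stereocentre).** Catalyst control may not override the Felkin–Anh preference of the α-alkoxy aldehyde, giving poor facial selectivity. (A reversed facial sense of the ligand alone would be met by using its enantiomer.) The fallback sets out from 19 and returns at 20. The anti adduct is made on purpose by the same alkynylation with (S,S)-ProPhenol, matched to the Felkin–Anh sense, giving the (4S)-hydroxy ynoate F4. C5′ is then inverted by Mitsunobu esterification with chloroacetic acid (PPh3, DIAD, toluene, 0 °C) to the chloroacetate F5, and the chloroacetyl group is removed under near-neutral conditions (thiourea, NaHCO3, MeOH/THF) to give 20.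

**Step 16 (key coupling).** Homocoupling or hydrodehalogenation of the two halides may compete with cross-coupling. The fallback is a polar alkyl–alkenyl coupling that sets out from 11 and returns at 23. Zinc insertion into the C12–I bond (Zn dust, LiCl, THF, 40 °C) gives the alkylzinc iodide F6, which is coupled with 22 under Negishi conditions (Pd(OAc)2, SPhos, THF/NMP, 20 °C) to give 23.

Further compounds
F1 | step 3 | 8α,17-epoxy-6α-(diethylsilyloxy)-13,14,15,16-tetranorlabdan-12-yl acetate | CC(=O)OCC[C@@H]1[C@@]2(C)CCCC(C)(C)[C@@H]2[C@@H](O[SiH](CC)CC)C[C@@]1(C3)O3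
F2 | step 3 | 6α-O,18-C-(diethylsilanediyl) oxasilinane of 8α,17-epoxy-13,14,15,16-tetranorlabdan-12-yl acetate | CC(=O)OCC[C@@H]1[C@@]2(C)CCC[C@@](C)(C[Si](CC)(CC)O5)[C@@H]2[C@@H]5C[C@@]1(C3)O3
F3 | step 3 | 8α,17-epoxy-6α,18-dihydroxy-13,14,15,16-tetranorlabdan-12-yl acetate | CC(=O)OCC[C@@H]1[C@@]2(C)CCC[C@@](C)(CO)[C@@H]2[C@@H](O)C[C@@]1(C3)O3
F4 | step 14 | methyl (4S)-4-[(4S,5R)-5-(1-bromoethenyl)-2,2-dimethyl-1,3-dioxolan-4-yl]-4-hydroxybut-2-ynoate | C=C(Br)[C@@H]1OC(C)(C)O[C@H]1[C@@H](O)C#CC(=O)OC
F5 | step 14 | methyl (4R)-4-[(4S,5R)-5-(1-bromoethenyl)-2,2-dimethyl-1,3-dioxolan-4-yl]-4-(chloroacetoxy)but-2-ynoate | C=C(Br)[C@@H]1OC(C)(C)O[C@H]1[C@H](OC(=O)CCl)C#CC(=O)OC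
F6 | step 16 | [6α,8α,18-tris(triethylsilyloxy)-13,14,15,16-tetranorlabdan-12-yl]zinc iodide | I[Zn]CC[C@@H]1[C@@]2(C)CCC[C@@](C)(CO[Si](CC)(CC)CC)[C@@H]2[C@@H](O[Si](CC)(CC)CC)C[C@@]1(C)O[Si](CC)(CC)CC
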